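## Analysis of the target

The target is a 3a,4,5,7a-tetrahydro-1H-indene: a cyclohexene (C3a, C4, C5, C6=C7, C7a) fused to a cyclopentene (C1, C2=C3, C3a, C7a), with both ring alkenes trisubstituted and methylated (C3, C7). It has five contiguous stereocentres, (1R,3aR,4R,5S,7aS). C4 and C5 are adjacent quaternary carbons whose methyls are cis (called the β face here). The carboxyl on C4 and the dienyl chain on C5 lie on the opposite (α) face. The ring fusion is trans (H-3a α, H-7a β), and the C1 methyl is β, cis to H-7a. The sensitive parts are the (1E,3E)-2-methyl-4-phenylbuta-1,3-dienyl chain (acid, electrophilic oxidants, ruthenium carbenes) and the neopentyl carboxylic acid. This acid is γ,δ-unsaturated towards C2=C3 and could lactonise onto C3 under strong acid, so the last steps must stay close to neutral. The hard points are the vicinal quaternary pair, the trans fusion next to the allylic methine C1, and two almost equivalent one-carbon arms on C4 and C5 that must end at different oxidation levels (CO2H and the alkenyl carbon C1'). The plan rests on one feature: C4 and C5, each with a methyl and a one-carbon oxidised arm on matching faces, are a masked cis-2,3-dimethylsuccinic unit, with C3a and C6 as the termini of a former diene. The six-membered ring therefore has a hidden mirror plane through the C4–C5 and C7–C7a bonds.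

## Retrosynthetic reasoning

**C4 carboxyl.** The acid 25 is taken back through aldehyde 24 to primary alcohol 23 and its silyl ether 22. The oxidation level at C4 is raised last so that no carboxyl or free hydroxyl sits next to an electrophilic enal while the chain is built.

**Side chain.** The C3'=C4' and C1'=C2' alkenes are cut by two carbonyl olefinations, leading through enal 21 to aldehyde 20 and alcohol 19. Aldehyde 20 has no α-hydrogen, and stabilised carbanion olefinations give both (E) alkenes. The chain comes after all metathesis chemistry because a styryl diene would not survive a ruthenium carbene.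

**Cyclopentene.** The C2=C3 bond of 18 is cut by ring-closing metathesis to triene 17. The two alkenyl arms on C3a and C7a are trans and diequatorial, so closure gives the trans fusion. At this stage C7 is already sp2, so C7a can no longer epimerise.

**C7 methyl.** The C7–CH3 bond of 17 is cut to enol triflate 16 and ketone 15. Kinetic enolisation of 15 can only reasonably occur at the C6 methylene, which fixes the C6=C7 position that a dehydration could not guarantee.

**C7a–C1 bond.** Ketone 15 is cut between C7a and C1 to the regiodefined enolate 14 (from silyl enol ether 13) and a symmetrical 1,3-dimethylallyl electrophile. The symmetrical allyl unit removes the branched/linear problem, and the extra carbon is lost later in the metathesis.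

**C3a–C3 bond.** Enol ether 13 is cut at C3a–C3 to enone 12 and an isopropenyl nucleophile. The β-carbon C3a sits next to quaternary C4, whose large silyloxymethyl group and small methyl differentiate the two faces.

**Telling the arms apart.** Enone 12 carries two different silyl ethers. They come from ketone 11 and keto ether 10, in which only the C5 hydroxymethyl group of hydroxy enone 9 has added to C3a. The C5 arm is 1,3 to C3a and closes a five-membered ether; the C4 arm could only close an oxetane. Ring size, not sterics, makes the distinction.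

**Absolute configuration.** Enone 9 comes from allylic alcohol 8 (via 7), formed by enantioselective β-elimination of meso epoxide 6 with a chiral lithium amide. Epoxide 6 comes from epoxy diol 5 and meso diol 4. The choice between the enantiotopic protons at C3a and C6 decides which quaternary carbon becomes C4.

**Six-membered ring.** Diol 4 is the reduction product of meso anhydride 3, which is cut at C3a–C4 and C5–C6 into buta-1,3-diene 1 and 2,3-dimethylmaleic anhydride 2. The cyclic dienophile delivers both quaternary carbons with the cis methyls in one step from two commercial compounds.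

## Alternatives that were turned down

**Alternative 1:** Disconnection at C4–C5. The forward key step would be an Ireland–Claisen rearrangement run as a ring contraction: a lactone C–O bond at C7 is exchanged, through a silyl ketene acetal, for the C4–C5 bond and the C6=C7 alkene, giving acid A1.
- For: both quaternary centres, the methylated ring alkene and the free C4 carboxyl appear in one event, and the two arms are born different (CO2H against a protected CH2O). On arm differentiation this is stronger than the chosen route, which spends three steps on it.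
- Against: the [3,3] shift must join two fully substituted carbons. Its stereochemical outcome relies on an assumed boat-like transition state of a ring-bound ketene acetal. Its substrate needs C3a, C7a, C1, a tertiary allylic C7–O centre and a defined (E)-trisubstituted alkene in place beforehand, and that tertiary allylic ester is prone to ionisation during enolisation.
- Comparison: the chosen plan makes the quaternary pair in its first step with no stereochemical risk and sets every later centre on a ring. It pays with more functional-group steps.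

**Alternative 2:** Disconnection of C1–C2 together with C2=C3. The forward key step would convert an acetyl group on C3a, with lithiated (trimethylsilyl)diazomethane, into an alkylidene carbene at C2. This inserts into a C–H bond of an ethyl group on C7a and closes the cyclopentene, giving methyl ester A2.
- For: a very late, reagent-light ring closure that needs no metathesis handles; on brevity of the endgame it is stronger.
- Against: C1 is created by insertion into one of two diastereotopic methylene C–H bonds, and nothing in the substrate distinguishes them, so C1 is uncontrolled. The C4 methyl hydrogens are also in 1,5 relation to the carbene. The dienyl chain is already present and can be cyclopropanated. A hindered neopentyl methyl ester must then be cleaved.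
- Comparison: the chosen plan sets C1 under catalyst control next to a correctable centre (C7a) and ends with a mild oxidation.

**Alternative 3:** Disconnection at C5–C6. The forward key step would be an intramolecular palladium-catalysed α-alkenylation: the C5 enolate of a γ-lactone (carbonyl C1') couples with a (Z)-alkenyl iodide at C6 and closes the cyclohexene onto an existing cyclopentene, giving tricyclic lactone A3.
- For: the cis-fused lactone forces the cis relation of the methyls, the arms are differentiated by the lactone itself, and the route is convergent. On these points it is as strong as or stronger than the chosen route.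
- Against: reductive elimination must form a quaternary carbon directly beside another quaternary carbon, at the limit of enolate alkenylation. The (Z)-iodide geometry must be made and kept. C4 must be set earlier on a cyclopentene that already has three stereocentres. The lactone holds the oxidation levels the wrong way round for a free-hydroxyl-free chain extension (C1' must be reduced while the C4 arm is a free CH2OH next to an enal).
- Comparison: the chosen plan offers a first step of known type, substituent-controlled later stereochemistry and orthogonally protected arms. It is longer and fully linear.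

Key step: step 1

Remark: ring carbons keep the indene numbering of the target in all intermediates. The sense of induction written for the chiral base (step 5) and the ligand (step 10) is an assumption from simpler substrates; the antipodal reagent is used if a model run shows the opposite sense.

Step 1
Reactants: 1 buta-1,3-diene; 2 2,3-dimethylmaleic anhydride
Product: 3 meso-cis-1,2-dimethylcyclohex-4-ene-1,2-dicarboxylic anhydride
Conditions: 1 (excess), BHT (cat.), toluene, sealed autoclave, 180 °C
Reagents that add atoms: none
Why: Thermal Diels–Alder reaction, a concerted suprafacial [4+2] cycloaddition; the closest known reaction type is the high-temperature cycloaddition of 2,3-dimethylmaleic anhydride with simple acyclic dienes. The cyclohexene ring closes by simultaneous formation of C3a–C4 and C5–C6 from the s-cis diene and the ring-locked Z-dienophile. The two new quaternary stereocentres C4 and C5 are controlled only by the dienophile geometry: syn addition must place both methyls on one face and both carbonyls on the other. The adduct is meso, so no absolute control is asked of this step. A symmetric diene and a symmetric dienophile leave no regiochemical question, and the unsubstituted diene leaves no endo/exo question. What the step needs is rate, because the tetrasubstituted dienophile is slow; hence excess diene, a radical inhibitor against diene polymerisation and a sealed vessel at about 180 °C. Unlike furan adducts, this adduct should not revert at that temperature.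

Step 2
Reactants: 3 meso-cis-1,2-dimethylcyclohex-4-ene-1,2-dicarboxylic anhydride
Product: 4 meso-(cis-1,2-dimethylcyclohex-4-ene-1,2-diyl)dimethanol
Conditions: LiAlH4, THF, 0 °C to reflux; Fieser work-up
Reagents that add atoms: none
Why: Hydride reduction of a cyclic anhydride to the 1,4-diol; neither carbonyl has an α-hydrogen, so the cis relationship cannot be lost.

Step 3
Reactants: 4 meso-(cis-1,2-dimethylcyclohex-4-ene-1,2-diyl)dimethanol
Product: 5 meso-(3,4-dimethyl-7-oxabicyclo[4.1.0]heptane-3,4-diyl)dimethanol with the epoxide oxygen cis to both CH2OH groups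
Conditions: VO(acac)2 (cat.), t-BuOOH (decane), CH2Cl2, 0 °C to rt
Reagents that add atoms: tert-butyl hydroperoxide, CC(C)(C)OO
Why: Hydroxyl-directed vanadium-catalysed epoxidation of a bishomoallylic alcohol; both CH2OH groups deliver oxygen to their own (α) face, so a single meso epoxide is expected, and an epoxide syn to the hydroxymethyl groups cannot be opened by them from the rear. A single diastereomer matters because the two epoxide diastereomers would be desymmetrised in opposite senses.

Step 4
Reactants: 5 meso epoxy diol
Product: 6 bis(triethylsilyl) ether of 5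
Conditions: Et3SiCl, imidazole, DMF, 0 °C to rt
Reagents that add atoms: chlorotriethylsilane, CC[Si](Cl)(CC)CC
Why: Silylation of both primary alcohols; triethylsilyl ethers tolerate lithium amides and are removed by methanolic acid in the next step.

Step 5
Reactants: 6 bis(triethylsilyl) ether of the meso epoxy diol
Product: 8 (1R,4R,5S)-4,5-bis(hydroxymethyl)-4,5-dimethylcyclohex-2-en-1-ol, via bis(triethylsilyl) allylic alcohol 7 (not isolated)
Conditions: lithium (R)-2-(pyrrolidin-1-ylmethyl)pyrrolidide [from (R)-1-(pyrrolidin-2-ylmethyl)pyrrolidine, n-BuLi], THF, 0 °C to rt; then HCl in MeOH, 0 °C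
Reagents that add atoms: none
Why: Enantioselective β-elimination of a meso epoxide by a chiral lithium amide (syn removal of one of the enantiotopic pseudoaxial protons at C3a or C6). The base decides which quaternary carbon lies next to the new alkene and so fixes the absolute configuration of C4 and C5; the (R)-base is written because the (S)-base turns cyclohexene oxide into (S)-cyclohex-2-enol and the (1R) sense is needed here. Acidic methanol then removes both triethylsilyl groups.

Step 6
Reactants: 8 (1R,4R,5S)-4,5-bis(hydroxymethyl)-4,5-dimethylcyclohex-2-en-1-ol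
Product: 10 (1R,5S,8R)-8-(hydroxymethyl)-5,8-dimethyl-6-oxabicyclo[3.2.1]octan-3-one, via hydroxy enone 9 (not isolated)
Conditions: MnO2, acetone, rt; filter; then CSA (cat.), CH2Cl2, rt
Reagents that add atoms: none
Why: MnO2 oxidises only the allylic alcohol; in enone 9 the C5 hydroxymethyl group, 1,3 to C3a, adds to the enone in an acid-catalysed intramolecular oxa-Michael reaction, whereas the C4 arm could only form an oxetane. The arms are thus told apart by ring size, and acid catalysis avoids an alkoxide on the C4 arm that could fragment by vinylogous retro-aldol loss of formaldehyde.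

Step 7
Reactants: 10 (1R,5S,8R)-8-(hydroxymethyl)-5,8-dimethyl-6-oxabicyclo[3.2.1]octan-3-one
Product: 11 (1R,5S,8R)-8-[(tert-butyldiphenylsilyloxy)methyl]-5,8-dimethyl-6-oxabicyclo[3.2.1]octan-3-one
Conditions: t-BuPh2SiCl, imidazole, DMF, rt
Reagents that add atoms: tert-butylchlorodiphenylsilane, CC(C)(C)[Si](Cl)(c1ccccc1)c1ccccc1
Why: Silylation of the only free hydroxyl; the bulky group stays on the C4 arm until step 18 and adds to the shielding of the α face in step 9.

Step 8
Reactants: 11 silyl-protected keto ether
Product: 12 (4R,5S)-5-[(tert-butyldimethylsilyloxy)methyl]-4-[(tert-butyldiphenylsilyloxy)methyl]-4,5-dimethylcyclohex-2-en-1-one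
Conditions: t-BuMe2SiCl, DBU, MeCN, rt to 50 °C
Reagents that add atoms: tert-butylchlorodimethylsilane, CC(C)(C)[Si](C)(C)Cl
Why: Base-induced retro-oxa-Michael (E1cB) opening: enolisation towards C7a expels the axial C3a–O bond and the released C5 alkoxide is trapped as its silyl ether, which draws the equilibrium to the enone with two different silyl ethers.

Step 9
Reactants: 12 differentially protected enone
Product: 13 (3R,4R,5S)-5-[(tert-butyldimethylsilyloxy)methyl]-4-[(tert-butyldiphenylsilyloxy)methyl]-4,5-dimethyl-3-(prop-1-en-2-yl)-1-(trimethylsilyloxy)cyclohex-1-ene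
Conditions: isopropenylmagnesium bromide, CuBr·SMe2 (cat.), Me3SiCl, THF, −78 to −40 °C; Et3N quench
Reagents that add atoms: isopropenylmagnesium bromide, CC(=C)[Mg]Br; chlorotrimethylsilane, C[Si](C)(C)Cl
Why: Copper-catalysed conjugate addition with silyl trapping. Axial attack at C3a from the β face is anti to the pseudoaxial CH2OSi group on C4 and meets only methyl groups, whereas α attack meets both silyloxymethyl groups; this should place the isopropenyl group cis to the methyls, and the enol ether stores the enolate regiochemistry at C7a.

Step 10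
Reactants: 13 trimethylsilyl enol ether
Product: 15 (2S,3R,4R,5S)-5-[(tert-butyldimethylsilyloxy)methyl]-4-[(tert-butyldiphenylsilyloxy)methyl]-4,5-dimethyl-2-[(2R,3E)-pent-3-en-2-yl]-3-(prop-1-en-2-yl)cyclohexan-1-one, via lithium enolate 14 (not isolated)
Conditions: MeLi, THF, 0 °C; then LiCl, Pd2(dba)3 (cat.), (S)-BINAP, rac-(E)-pent-3-en-2-yl methyl carbonate, −78 °C to rt
Reagents that add atoms: (E)-pent-3-en-2-yl methyl carbonate, C/C=C/C(C)OC(=O)OC
Why: Tsuji–Trost allylic alkylation of a non-stabilised lithium ketone enolate released regiospecifically by MeLi. The 1,3-dimethylallyl complex of palladium is symmetrical, so there is no branched/linear issue, and the chiral ligand selects the allyl terminus and hence the configuration at C1; which ligand enantiomer gives (R) at C1 must be settled on a model. C7a is alkylated anti to the isopropenyl group and, being α to the ketone, can be equilibrated to the trans-diequatorial isomer.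

Step 11
Reactants: 15 allylated ketone
Product: 16 (3S,4R,5R,6S)-3-[(tert-butyldimethylsilyloxy)methyl]-4-[(tert-butyldiphenylsilyloxy)methyl]-3,4-dimethyl-6-[(2R,3E)-pent-3-en-2-yl]-5-(prop-1-en-2-yl)cyclohex-1-en-1-yl trifluoromethanesulfonate
Conditions: KN(SiMe3)2, THF, −78 °C; then N-(5-chloropyridin-2-yl)bis(trifluoromethanesulfonimide), −78 to −20 °C
Reagents that add atoms: N-(5-chloropyridin-2-yl)bis(trifluoromethanesulfonimide), O=S(=O)(N(c1ccc(Cl)cn1)S(=O)(=O)C(F)(F)F)C(F)(F)F
Why: Kinetic enolate triflation; the hindered amide takes a proton from the C6 methylene and not from the C7a methine that carries a branched substituent, which places the alkene at C6=C7.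

Step 12
Reactants: 16 enol triflate
Product: 17 (3S,4R,5R,6S)-3-[(tert-butyldimethylsilyloxy)methyl]-4-[(tert-butyldiphenylsilyloxy)methyl]-1,3,4-trimethyl-6-[(2R,3E)-pent-3-en-2-yl]-5-(prop-1-en-2-yl)cyclohex-1-ene
Conditions: MeZnCl, Pd(PPh3)4 (cat.), THF, 60 °C
Reagents that add atoms: methylzinc chloride, C[Zn]Cl
Why: Negishi cross-coupling of an alkenyl triflate with a methylzinc reagent under zerovalent palladium; the alkene position is retained, and after this step C7a is no longer epimerisable.

Step 13
Reactants: 17 triene
Product: 18 (1R,3aR,4R,5S,7aS)-5-[(tert-butyldimethylsilyloxy)methyl]-4-[(tert-butyldiphenylsilyloxy)methyl]-1,3,4,5,7-pentamethyl-3a,4,5,7a-tetrahydro-1H-indene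
Conditions: second-generation Grubbs catalyst RuCl2(=CHPh)(PCy3)(H2IMes) (cat.), toluene, 80 °C
Reagents that add atoms: none
Why: Ring-closing metathesis between the propenyl group (initiation site) and the 1,1-disubstituted isopropenyl group gives the trisubstituted C2=C3 alkene with loss of a C3 olefin. The two arms are trans-diequatorial, so the cyclopentene closes trans-fused, and the trisubstituted C6=C7 alkene is inert.

Step 14
Reactants: 18 bis-silyl bicyclic diene
Product: 19 [(1R,3aR,4R,5S,7aS)-4-[(tert-butyldiphenylsilyloxy)methyl]-1,3,4,5,7-pentamethyl-3a,4,5,7a-tetrahydro-1H-inden-5-yl]methanol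
Conditions: HF·pyridine, pyridine, THF, 0 °C to rt
Reagents that add atoms: none
Why: Selective desilylation; under buffered HF·pyridine a tert-butyldimethylsilyl ether is cleaved much faster than a tert-butyldiphenylsilyl ether.

Step 15
Reactants: 19 C5 hydroxymethyl compound
Product: 20 (1R,3aR,4R,5S,7aS)-4-[(tert-butyldiphenylsilyloxy)methyl]-1,3,4,5,7-pentamethyl-3a,4,5,7a-tetrahydro-1H-indene-5-carbaldehyde
Conditions: Dess–Martin periodinane, NaHCO3, CH2Cl2, rt
Reagents that add atoms: none
Why: Dess–Martin oxidation; C5 is quaternary, so the β,γ-unsaturated aldehyde cannot enolise or move into conjugation.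

Step 16
Reactants: 20 C5 aldehyde
Product: 21 (2E)-3-[(1R,3aR,4R,5R,7aS)-4-[(tert-butyldiphenylsilyloxy)methyl]-1,3,4,5,7-pentamethyl-3a,4,5,7a-tetrahydro-1H-inden-5-yl]-2-methylprop-2-enal (same spatial arrangement at C5; only the descriptor changes)
Conditions: Ph3P=C(CH3)CHO, toluene, 110 °C
Reagents that add atoms: 2-(triphenylphosphoranylidene)propanal, CC(C=O)=P(c1ccccc1)(c1ccccc1)c1ccccc1
Why: Wittig olefination with a stabilised ylide; reversible addition places the formyl group trans to the bulky C5 substituent, giving the (E)-enal. The neopentyl aldehyde is slow, hence the temperature.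

Step 17
Reactants: 21 enal
Product: 22 tert-butyl{[(1R,3aR,4R,5S,7aS)-1,3,4,5,7-pentamethyl-5-[(1E,3E)-2-methyl-4-phenylbuta-1,3-dien-1-yl]-3a,4,5,7a-tetrahydro-1H-inden-4-yl]methoxy}diphenylsilane
Conditions: (EtO)2P(O)CH2Ph, NaH, THF, 0 °C to rt
Reagents that add atoms: diethyl benzylphosphonate, CCOP(=O)(Cc1ccccc1)OCC
Why: Horner–Wadsworth–Emmons olefination with the benzylphosphonate anion gives the (E)-styryl alkene; with the C4 arm silylated there is no hydroxyl that could add to the enal.

Step 18
Reactants: 22 silyl-protected diene
Product: 23 [(1R,3aR,4R,5S,7aS)-1,3,4,5,7-pentamethyl-5-[(1E,3E)-2-methyl-4-phenylbuta-1,3-dien-1-yl]-3a,4,5,7a-tetrahydro-1H-inden-4-yl]methanol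
Conditions: Bu4NF, THF, rt to 50 °C
Reagents that add atoms: none
Why: Fluoride cleavage of the remaining silyl ether; the diene and both ring alkenes are inert to fluoride.

Step 19
Reactants: 23 C4 hydroxymethyl compound
Product: 24 (1R,3aR,4R,5S,7aS)-1,3,4,5,7-pentamethyl-5-[(1E,3E)-2-methyl-4-phenylbuta-1,3-dien-1-yl]-3a,4,5,7a-tetrahydro-1H-indene-4-carbaldehyde
Conditions: Dess–Martin periodinane, NaHCO3, CH2Cl2, rt
Reagents that add atoms: none
Why: Dess–Martin oxidation of the neopentyl alcohol under buffered conditions that leave the diene untouched.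

Step 20
Reactants: 24 C4 aldehyde
Product: 25 27-nor-zyggomphic acid B, (1R,3aR,4R,5S,7aS)-1,3,4,5,7-pentamethyl-5-[(1E,3E)-2-methyl-4-phenylbuta-1,3-dien-1-yl]-3a,4,5,7a-tetrahydro-1H-indene-4-carboxylic acid
Conditions: NaClO2, NaH2PO4, 2-methylbut-2-ene, t-BuOH/H2O, rt
Reagents that add atoms: sodium chlorite, [Na+].[O-]Cl=O
Why: Pinnick oxidation of a non-enolisable aldehyde; 2-methylbut-2-ene scavenges hypochlorous acid before it can attack the diene, and the mildly acidic buffer should not lactonise the γ,δ-unsaturated acid.

## Compound list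

1 | buta-1,3-diene | C=CC=C | starting material
2 | 2,3-dimethylmaleic anhydride | CC1=C(C)C(=O)OC1=O | starting material
3 | meso-cis-1,2-dimethylcyclohex-4-ene-1,2-dicarboxylic anhydride | C[C@]12CC=CC[C@@]1(C)C(=O)OC2=O | intermediate
4 | meso-(cis-1,2-dimethylcyclohex-4-ene-1,2-diyl)dimethanol | OC[C@]1(C)CC=CC[C@]1(C)CO | intermediate
5 | meso-(3,4-dimethyl-7-oxabicyclo[4.1.0]heptane-3,4-diyl)dimethanol, epoxide cis to both CH2OH | O1[C@@H]2C[C@](C)(CO)[C@](C)(CO)C[C@H]12 | intermediate
6 | bis(triethylsilyl) ether of 5 | O1[C@@H]2C[C@](C)(CO[Si](CC)(CC)CC)[C@](C)(CO[Si](CC)(CC)CC)C[C@H]12 | intermediate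
7 | (1R,4R,5S)-4,5-dimethyl-4,5-bis[(triethylsilyloxy)methyl]cyclohex-2-en-1-ol | O[C@@H]1C[C@](C)(CO[Si](CC)(CC)CC)[C@](C)(CO[Si](CC)(CC)CC)C=C1 | intermediate
8 | (1R,4R,5S)-4,5-bis(hydroxymethyl)-4,5-dimethylcyclohex-2-en-1-ol | O[C@@H]1C[C@](C)(CO)[C@](C)(CO)C=C1 | intermediate
9 | (4R,5S)-4,5-bis(hydroxymethyl)-4,5-dimethylcyclohex-2-en-1-one | O=C1C[C@](C)(CO)[C@](C)(CO)C=C1 | intermediate
10 | (1R,5S,8R)-8-(hydroxymethyl)-5,8-dimethyl-6-oxabicyclo[3.2.1]octan-3-one | O=C1C[C@]2(C)CO[C@H](C1)[C@@]2(C)CO | intermediate
11 | (1R,5S,8R)-8-[(tert-butyldiphenylsilyloxy)methyl]-5,8-dimethyl-6-oxabicyclo[3.2.1]octan-3-one | O=C1C[C@]2(C)CO[C@H](C1)[C@@]2(C)CO[Si](c3ccccc3)(c3ccccc3)C(C)(C)C | intermediate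
12 | (4R,5S)-5-[(tert-butyldimethylsilyloxy)methyl]-4-[(tert-butyldiphenylsilyloxy)methyl]-4,5-dimethylcyclohex-2-en-1-one | O=C1C[C@](C)(CO[Si](C)(C)C(C)(C)C)[C@](C)(CO[Si](c2ccccc2)(c2ccccc2)C(C)(C)C)C=C1 | intermediate
13 | (3R,4R,5S)-trimethylsilyl enol ether with 3-isopropenyl group (C3a isopropenyl cis to the methyls) | C1=C(O[Si](C)(C)C)C[C@](C)(CO[Si](C)(C)C(C)(C)C)[C@](C)(CO[Si](c2ccccc2)(c2ccccc2)C(C)(C)C)[C@H]1C(C)=C | intermediate
14 | lithium enolate corresponding to 13 | C1=C(O[Li])C[C@](C)(CO[Si](C)(C)C(C)(C)C)[C@](C)(CO[Si](c2ccccc2)(c2ccccc2)C(C)(C)C)[C@H]1C(C)=C | intermediate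
15 | (2S,3R,4R,5S)-5-[(tert-butyldimethylsilyloxy)methyl]-4-[(tert-butyldiphenylsilyloxy)methyl]-4,5-dimethyl-2-[(2R,3E)-pent-3-en-2-yl]-3-(prop-1-en-2-yl)cyclohexan-1-one | O=C1C[C@](C)(CO[Si](C)(C)C(C)(C)C)[C@](C)(CO[Si](c2ccccc2)(c2ccccc2)C(C)(C)C)[C@@H](C(C)=C)[C@@H]1[C@H](C)/C=C/C | intermediate
16 | (3S,4R,5R,6S)-enol triflate of 15 (alkene C6=C7) | FC(F)(F)S(=O)(=O)OC1=C[C@](C)(CO[Si](C)(C)C(C)(C)C)[C@](C)(CO[Si](c2ccccc2)(c2ccccc2)C(C)(C)C)[C@@H](C(C)=C)[C@@H]1[C@H](C)/C=C/C | intermediate
17 | (3S,4R,5R,6S)-1,3,4-trimethylcyclohexene triene (triflate of 16 replaced by CH3) | CC1=C[C@](C)(CO[Si](C)(C)C(C)(C)C)[C@](C)(CO[Si](c2ccccc2)(c2ccccc2)C(C)(C)C)[C@@H](C(C)=C)[C@@H]1[C@H](C)/C=C/C | intermediate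
18 | (1R,3aR,4R,5S,7aS)-5-[(tert-butyldimethylsilyloxy)methyl]-4-[(tert-butyldiphenylsilyloxy)methyl]-1,3,4,5,7-pentamethyl-3a,4,5,7a-tetrahydro-1H-indene | CC1=C[C@](C)(CO[Si](C)(C)C(C)(C)C)[C@](C)(CO[Si](c3ccccc3)(c3ccccc3)C(C)(C)C)[C@H]2C(C)=C[C@@H](C)[C@H]12 | intermediate
19 | C5 hydroxymethyl compound (C4 arm silylated) | CC1=C[C@](C)(CO)[C@](C)(CO[Si](c3ccccc3)(c3ccccc3)C(C)(C)C)[C@H]2C(C)=C[C@@H](C)[C@H]12 | intermediate
20 | C5 carbaldehyde | CC1=C[C@](C)(C=O)[C@](C)(CO[Si](c3ccccc3)(c3ccccc3)C(C)(C)C)[C@H]2C(C)=C[C@@H](C)[C@H]12 | intermediate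
21 | (2E)-2-methylprop-2-enal on C5 | CC1=C[C@](C)(/C=C(C)/C=O)[C@](C)(CO[Si](c3ccccc3)(c3ccccc3)C(C)(C)C)[C@H]2C(C)=C[C@@H](C)[C@H]12 | intermediate
22 | (1E,3E)-dienyl compound, C4 arm as tert-butyldiphenylsilyl ether | CC1=C[C@](C)(/C=C(C)/C=C/c3ccccc3)[C@](C)(CO[Si](c4ccccc4)(c4ccccc4)C(C)(C)C)[C@H]2C(C)=C[C@@H](C)[C@H]12 | intermediate
23 | C4 hydroxymethyl dienyl compound | CC1=C[C@](C)(/C=C(C)/C=C/c3ccccc3)[C@](C)(CO)[C@H]2C(C)=C[C@@H](C)[C@H]12 | intermediate
24 | C4 carbaldehyde | CC1=C[C@](C)(/C=C(C)/C=C/c3ccccc3)[C@](C)(C=O)[C@H]2C(C)=C[C@@H](C)[C@H]12 | intermediate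
25 | 27-nor-zyggomphic acid B | CC1=C[C@](C)(/C=C(C)/C=C/c2ccccc2)[C@](C)(C(=O)O)[C@H]2C(C)=C[C@@H](C)[C@H]12 | target

## Step count and least certain steps

Total step count: 20. Longest linear sequence: 20 steps (from 1 and 2; the route is fully linear).

**Step 1 (key step).** The cycloaddition may stall: the tetrasubstituted dienophile reacts slowly, and at the temperature needed the diene is consumed by self-dimerisation and polymerisation. Fallback, setting out from 1: cycloaddition with citraconic anhydride, which has one methyl fewer and reacts near 100 °C, gives rac-cis-3a-methyl-3a,4,7,7a-tetrahydro-2-benzofuran-1,3-dione F1. NaBH4 in THF reduces the carbonyl flanked by the quaternary carbon, the usual sense for unsymmetrical cyclic anhydrides, to rac-cis-3a-methyl-3a,4,7,7a-tetrahydro-2-benzofuran-1(3H)-one F2. LiN(iPr)2 then MeI methylates the ring-fusion α-carbon, and the cis-fused bicyclic enolate is expected to give rac-cis-3a,7a-dimethyl-3a,4,7,7a-tetrahydro-2-benzofuran-1(3H)-one F3. LiAlH4 reduces F3 to meso diol 4, where the route is rejoined. The second quaternary centre is then made by alkylation, not in the cycloaddition.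

**Step 5.** Enantiotopic discrimination may be low or slow, because the proton to be removed sits next to a quaternary carbon and syn to an axial silyloxymethyl group; the sense of induction may also differ from that of the parent epoxide. Fallback, setting out from 6: rearrangement with achiral LiNEt2 gives 7 together with its enantiomer, (1S,4S,5R)-4,5-dimethyl-4,5-bis[(triethylsilyloxy)methyl]cyclohex-2-en-1-ol F4. Kinetic resolution by acylation with isobutyric anhydride and a catalytic amount of one enantiomer of benzotetramisole (2-phenyl-2,3-dihydroimidazo[2,1-b][1,3]benzothiazole), chosen so that the unwanted alcohol is converted into its isobutyrate F5, leaves 7 unreacted. It is separated and passed through the acidic methanol treatment to 8. The route is rejoined at 7.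

**Step 6.** Ring closure of the hydroxy enone may be incomplete, or the γ-hydroxymethyl enone may fragment before it closes. Fallback, setting out from 8: iodoetherification with N-iodosuccinimide in MeCN (5-exo attack of the C5 arm on C3a, iodine on C7a) gives 8-(hydroxymethyl)-2-iodo-5,8-dimethyl-6-oxabicyclo[3.2.1]octan-3-ol F6. t-BuPh2SiCl and imidazole protect the primary alcohol to give silyl ether F7. Dess–Martin oxidation gives the α-iodo ketone F8. Zinc dust in AcOH/THF effects reductive β-elimination to (4R,5S)-4-[(tert-butyldiphenylsilyloxy)methyl]-5-(hydroxymethyl)-4,5-dimethylcyclohex-2-en-1-one F9. t-BuMe2SiCl and imidazole give 12, where the route is rejoined. Here the enone appears only after the C4 arm is protected.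

**Step 9.** Addition to the neopentyl β-carbon may be slow, and the face selectivity, which rests on methyl versus silyloxymethyl, may be insufficient. Fallback, setting out from 12: rhodium-catalysed conjugate addition of isopropenylboronic acid pinacol ester ([Rh(cod)Cl]2, one enantiomer of BINAP chosen to reinforce β attack, KOH, dioxane/H2O) gives (3R,4R,5S)-5-[(tert-butyldimethylsilyloxy)methyl]-4-[(tert-butyldiphenylsilyloxy)methyl]-4,5-dimethyl-3-(prop-1-en-2-yl)cyclohexan-1-one F10. LiN(iPr)2 at −78 °C removes a proton from the less hindered C7a methylene and gives lithium enolate 14, where the route is rejoined.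

**Step 10.** The hindered enolate may react sluggishly with the allyl complex, and ligand and substrate may be mismatched, eroding control at C1. Fallback, setting out from 14: aldol addition to acetaldehyde gives the 2-(1-hydroxyethyl) ketone F11. MsCl/Et3N gives its mesylate F12, and DBU eliminates to the (E)-2-ethylidene ketone F13. Conjugate addition of LiCu[(E)-CH=CHCH3]2 with Me3SiCl, followed by acidic work-up under equilibrating conditions, gives 15, where the route is rejoined. A(1,3) strain with the ethylidene methyl should push the neighbouring isopropenyl group axial, so that the cuprate adds to C1 from the opposite face. The C1 centre is then set by substrate control in a C1–C2 bond formation, not by the catalyst.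

**Step 16.** The stabilised ylide may fail to add to an aldehyde flanked by two quaternary carbons. Fallback, setting out from 20: Horner–Wadsworth–Emmons reaction with triethyl 2-phosphonopropionate and NaH gives the ethyl (2E)-2-methylprop-2-enoate F14. iBu2AlH reduces it to the (2E)-2-methylprop-2-en-1-ol F15, and MnO2 oxidises this allylic alcohol to 21, where the route is rejoined.

## Further compounds

F1 | step 1 | rac-cis-3a-methyl-3a,4,7,7a-tetrahydro-2-benzofuran-1,3-dione | C[C@]12CC=CC[C@H]1C(=O)OC2=O
F2 | step 1 | rac-cis-3a-methyl-3a,4,7,7a-tetrahydro-2-benzofuran-1(3H)-one | C[C@]12CC=CC[C@H]1C(=O)OC2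
F3 | step 1 | rac-cis-3a,7a-dimethyl-3a,4,7,7a-tetrahydro-2-benzofuran-1(3H)-one | C[C@]12CC=CC[C@@]1(C)C(=O)OC2
F4 | step 5 | (1S,4S,5R)-4,5-dimethyl-4,5-bis[(triethylsilyloxy)methyl]cyclohex-2-en-1-ol | O[C@H]1C[C@@](C)(CO[Si](CC)(CC)CC)[C@@](C)(CO[Si](CC)(CC)CC)C=C1
F5 | step 5 | isobutyrate of F4 | CC(C)C(=O)O[C@H]1C[C@@](C)(CO[Si](CC)(CC)CC)[C@@](C)(CO[Si](CC)(CC)CC)C=C1
F6 | step 6 | 8-(hydroxymethyl)-2-iodo-5,8-dimethyl-6-oxabicyclo[3.2.1]octan-3-ol (iodine trans to the ether oxygen on C1, hydroxyl cis to the ether bridge) | O[C@@H]1C[C@]2(C)CO[C@H]([C@H]1I)[C@@]2(C)CO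
F7 | step 6 | tert-butyldiphenylsilyl ether of the primary alcohol of F6 | O[C@@H]1C[C@]2(C)CO[C@H]([C@H]1I)[C@@]2(C)CO[Si](c3ccccc3)(c3ccccc3)C(C)(C)C
F8 | step 6 | 8-[(tert-butyldiphenylsilyloxy)methyl]-2-iodo-5,8-dimethyl-6-oxabicyclo[3.2.1]octan-3-one | O=C1C[C@]2(C)CO[C@H]([C@H]1I)[C@@]2(C)CO[Si](c3ccccc3)(c3ccccc3)C(C)(C)C
F9 | step 6 | (4R,5S)-4-[(tert-butyldiphenylsilyloxy)methyl]-5-(hydroxymethyl)-4,5-dimethylcyclohex-2-en-1-one | O=C1C[C@](C)(CO)[C@](C)(CO[Si](c2ccccc2)(c2ccccc2)C(C)(C)C)C=C1
F10 | step 9 | (3R,4R,5S)-5-[(tert-butyldimethylsilyloxy)methyl]-4-[(tert-butyldiphenylsilyloxy)methyl]-4,5-dimethyl-3-(prop-1-en-2-yl)cyclohexan-1-one | O=C1C[C@](C)(CO[Si](C)(C)C(C)(C)C)[C@](C)(CO[Si](c2ccccc2)(c2ccccc2)C(C)(C)C)[C@@H](C(C)=C)C1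
F11 | step 10 | 2-(1-hydroxyethyl) ketone (carbinol epimers), 2,3-trans | O=C1C[C@](C)(CO[Si](C)(C)C(C)(C)C)[C@](C)(CO[Si](c2ccccc2)(c2ccccc2)C(C)(C)C)[C@@H](C(C)=C)[C@@H]1C(C)O
F12 | step 10 | mesylate of F11 | O=C1C[C@](C)(CO[Si](C)(C)C(C)(C)C)[C@](C)(CO[Si](c2ccccc2)(c2ccccc2)C(C)(C)C)[C@@H](C(C)=C)[C@@H]1C(C)OS(C)(=O)=O
F13 | step 10 | (2E)-2-ethylidene ketone | O=C1C[C@](C)(CO[Si](C)(C)C(C)(C)C)[C@](C)(CO[Si](c2ccccc2)(c2ccccc2)C(C)(C)C)[C@@H](C(C)=C)/C1=C\C
F14 | step 16 | ethyl (2E)-2-methyl-3-(inden-5-yl)prop-2-enoate analogue of 21 | CC1=C[C@](C)(/C=C(C)/C(=O)OCC)[C@](C)(CO[Si](c3ccccc3)(c3ccccc3)C(C)(C)C)[C@H]2C(C)=C[C@@H](C)[C@H]12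
F15 | step 16 | (2E)-2-methylprop-2-en-1-ol analogue of 21 | CC1=C[C@](C)(/C=C(C)/CO)[C@](C)(CO[Si](c3ccccc3)(c3ccccc3)C(C)(C)C)[C@H]2C(C)=C[C@@H](C)[C@H]12
A1 | alternative 1 | cyclohexene acid with both quaternary centres, 4-methoxybenzyloxymethyl on C5, isopropenyl on C3a and but-3-en-2-yl on C7a | CC1=C[C@](C)(COCc2ccc(OC)cc2)[C@](C)(C(=O)O)[C@@H](C(C)=C)[C@@H]1[C@H](C)C=C
A2 | alternative 2 | methyl ester of 25 | CC1=C[C@](C)(/C=C(C)/C=C/c2ccccc2)[C@](C)(C(=O)OC)[C@H]2C(C)=C[C@@H](C)[C@H]12
A3 | alternative 3 | tricyclic cis-fused γ-lactone with both quaternary centres | CC1=C[C@]2(C)C(=O)OC[C@]2(C)[C@H]3C(C)=C[C@@H](C)[C@H]13
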